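All constants are made up; no experiment stands behind them.

If a catalyst dies as it works, weigh what it can still buy against what equilibrium allows.

    starting material + reagent + free catalyst ⇌ target + free catalyst, rate k1*[starting material]*[reagent]*[free catalyst] forward; the back reaction follows from the equilibrium constant (K1 = 0.092 /M, k1 = 0.050 /M²/s, Ea1 = 59.0 kJ/mol, ΔH1 = −13.0 kJ/mol)
    free catalyst + target ⇌ idle complex, settled at all times (K2 = 0.58 /M, ΔH2 = −17.0 kJ/mol)
    reagent + target ⇌ idle adduct, settled at all times (K3 = 0.16 /M, ΔH3 = −26.0 kJ/mol)
    starting material + free catalyst → spent catalyst (k4 = 0.0020 /M/s, Ea4 = 82.0 kJ/mol)
    (constants at 60 °C)

| flask | starting material | reagent | free catalyst | temperature | time |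
|---|---|---|---|---|---|
| alpha | 1.5 M | 3.00 M | 15 mM | 80 °C | 40 min |
| eta | 1.5 M | 3.00 M | 15 mM | 120 °C | 40 min |
| gamma | 1.5 M | 3.00 M | 15 mM | 100 °C | 40 min |
| zeta | 1.5 M | 3.00 M | 15 mM | 60 °C | 40 min |

- the flask with the highest amount of target, in percent of the starting material charged ("all alike" if they lie within 1.5 percentage points) (alpha / eta / gamma / zeta / all alike)
- final target, as a percentage of the starting material charged, in alpha
- final target, as a percentage of the starting material charged, in eta
- final target, as a percentage of the starting material charged, in gamma
- final target, as a percentage of the starting material charged, in zeta

- what is said of target includes idle complex and idle adduct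
- all constants are for 60 °C and move with temperature by the activation energies and enthalpies

Solve the early end first. While the flask is far from balance, the making step and the loss step both run on c(starting material) and c(free catalyst), so both concentrations cancel from their ratio. Each catalyst lost therefore buys 75.0 turnovers at the coldest temperature; this is the partition ratio of a suicide substrate. Multiply by c(free catalyst) charged and divide by c(starting material) charged: that is the budget, in percent of the starting material. Temperature scales it by the speed-up of the making step over that of the loss step.

Now solve the late end. At balance, free target over starting material equals the equilibrium constant times c(reagent), so take that product at the charge as the ceiling. Depletion lowers this figure and the idle adduct raises it, and I let the two offset each other.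

Join the ends. Net gain shrinks with the distance left to the ceiling, so the share of the ceiling reached is one minus e to the minus reach.

| flask | budget | ceiling | reach | share | target |
|---|---|---|---|---|---|
| zeta, 60 °C | 75.0% | 27.6% | 2.72 | 93.4% | 25.8% |
| eta, 120 °C | 21.1% | 13.5% | 1.57 | 79.1% | 10.7% |

Read the reach column first: the reach, budget divided by ceiling, contains no c(reagent), since reagent stands in both. Going from zeta to eta, the budget shrinks by more than the ceiling, so the reach of eta is lower than that of zeta. Yet eta's reach still stands above one. Read the last column next: my target for zeta is higher than my target for eta. Alpha and gamma lie between them in temperature, so I commit to zeta.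

The forecast also names zeta, with 24.8% in zeta, 18.3% in alpha, 13.7% in gamma and 10.4% in eta, on these grounds: “Catalyst death has a higher activation energy than the main reaction, so the hotter flasks lose their catalyst before reaching even that lower ceiling”. My figure for zeta stands above the forecast's, and so does my figure for eta.

The simulation gives zeta as the best flask, with 23.8% in zeta, 17.8% in alpha, 13.4% in gamma and 10.3% in eta.

Zeta's reach of 2.72 puts its budget above its ceiling. The reverse step holds zeta's target down: strike it and the figure rises from 23.8% to 57.3%, which is 44% of what is missing. Strike the loss step instead and zeta reads 24.7%, so catalyst loss is not what holds zeta down, though 99.2% of its catalyst ends spent. Now cut zeta's reagent to 1.2 M: the reach stays 2.72, the ceiling becomes 11.0%, the reckoning gives 10.3%, and that neighbour flask reads 9.51%.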